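The data stem from a simulated flask from invented constants; noise was put on by code.

I am backing Saturday's flask: leave its bath at −20 °C, and expect little from Friday's once it is warmed.

| flask | substrate | temperature | remark | time |
|---|---|---|---|---|
| oak | 0.045 M | −25 °C | run made earlier |  |
| ash | 0.14 M | −8 °C | run made earlier |  |
| Friday's | 0.11 M |  | at −20 °C until 50 min, from then on at 5 °C | 3.0 h |
| Saturday's | 0.030 M |  | at −20 °C throughout | 3.0 h |

- oak (time / min: target / %, substrate / %): 30.0: 3, 73; 60.0: 7, 58; 90.0: 11, 48; 120: 11, 47
- ash (time / min: target / %, substrate / %): 15.0: 14, 44; 30.0: 21, 32; 50.0: 27, 29; 60.0: 24, 22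

(each reading ± 2 percentage points)



* the flask that ends with the higher amount of target, in percent of the substrate charged, or "neither" when 2 percentage points or less lies between them (Friday's / Saturday's / neither)
* final target, as a percentage of the substrate charged, in Friday's
* final target, as a percentage of the substrate charged, in Saturday's

Here is what the flask holds. At ash's last reading, target is 30.8% of the substrate lost. Target (a kinetic product) does not stay, though: ash reads 27% at 50.0 min and 24% at 60.0 min. That drop of 3 percentage points barely clears the scatter of 2 points per reading, so what follows is soft. Taken as decay, it gives target's half-life against loss, 58.8 min as read at −8 °C. A molecule of target then survives a hold with this chance: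

survival = 2^(−hold / half-life)

Friday's: hold 130 min, survival 21.6%

Friday's: target ≈ 30.8% × 21.6% = 6.65%

Friday's warm hold outlasts that half-life, and its bath is warmer than ash, so I lean below that figure. Saturday's is colder than ash, but warmer than oak and longer. Oak shows no fall, reading 11% then 11%, so I expect Saturday's to pass 11%, which already stands beyond the margin of 2 points above my Friday's figure.

The forecast differs, naming Friday's with 27% against 11% for Saturday's, and noting for Friday's “with possible later loss”.

Friday's ends at 0% target and Saturday's at 23.7%, so Saturday's ends higher.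

    substrate ⇌ intermediate B (K = 0.660, k = 1.21 h⁻¹, Ea = 81.0 kJ mol⁻¹, ΔH = −3.00 kJ mol⁻¹)
    substrate → intermediate A (k = 0.318 h⁻¹, Ea = 71.0 kJ mol⁻¹)
    intermediate B → side product (k = 0.0703 h⁻¹, Ea = 82.0 kJ mol⁻¹)
    intermediate C → side product (k = 0.0541 h⁻¹, Ea = 87.0 kJ mol⁻¹)
    target → over-reaction product (k = 0.290 h⁻¹, Ea = 79.0 kJ mol⁻¹)
    intermediate A ⇌ intermediate C (K = 1.77, k = 4.04 h⁻¹, Ea = 71.0 kJ mol⁻¹, ΔH = −73.0 kJ mol⁻¹)
    intermediate A → target (k = 3.95 h⁻¹, Ea = 72.0 kJ mol⁻¹)
    (constants at −20 °C)

Friday's held 8.61% target at the change of temperature; the survival of 21.6%, reckoned with the half-life read at −8 °C and not at Friday's 5 °C, gives 1.86% of the charge, whereas the flask ends at 0%. A neighbouring flask, like Saturday's but kept at −5 °C, is warmer than ash. Over 3.0 h the same reckoning, still with the half-life read at −8 °C, gives survival 12.0%, and with the share of 30.8% that makes 3.70% target. That neighbouring flask holds over-reaction product at 82.3% and target at 1.52%.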